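**Plan**

1. Retrosynthetic cuts, in this order: O1–C8a (aryl ether bond that closes ring C); C2–O back to a C2 carbonyl; C2–C3 (Claisen); C6–C1′ (Heck) and C6–I; C4a–C4 (C-acetylation of 5-fluororesorcinol).
2. Forward order: ring A is bought as 5-fluororesorcinol; acetyl enters next to fluorine and iodine between the two hydroxyls; the C10 chain of (S)-β-citronellene is joined at C6; ring B arrives as a benzoate; ring C is closed in the last step but one.
3. Enabling feature: in ring A, C8a is ortho to C4a, which carries the C4 carbonyl, so a C8a–F bond is a vinylogous acyl fluoride that the C2 oxygen can displace through a six-membered transition state.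
4. What the closure settles: fluorine marks only one of the two positions ortho to the acyl group, so the chain must end at C6 and not at C8; the bond made is O–aryl, so the closure itself makes or breaks no bond at C2.
5. Stereochemistry: C3′ (S) is bought with (S)-β-citronellene; C2 (S) is set before ring closure by asymmetric transfer hydrogenation of the ring-B carbonyl with RuCl(p-cymene)[(S,S)-TsDPEN].

Key step: step 8

Assumption: 5-fluororesorcinol, (S)-β-citronellene and methyl 3,4-dihydroxybenzoate are taken as commercial; all four phenols are carried as methoxymethyl (MOM) ethers.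

**Route**

Step 1
Reactants: 1 5-fluororesorcinol (5-fluorobenzene-1,3-diol)
Product: 2 1-(2-fluoro-4,6-dihydroxyphenyl)ethan-1-one
Conditions: AcOH, ZnCl2, 140 °C
Reagents that add atoms: acetic acid, CC(=O)O
Why: Nencki-type Friedel–Crafts C-acylation of a resorcinol goes para to one hydroxyl and ortho to the other, which in 1 is the carbon next to fluorine (both such carbons are equivalent), as in the conversion of resorcinol into resacetophenone.

Step 2
Reactants: 2 1-(2-fluoro-4,6-dihydroxyphenyl)ethan-1-one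
Product: 3 1-(6-fluoro-2,4-dihydroxy-3-iodophenyl)ethan-1-one
Conditions: I2 (0.4 equiv), HIO3 (0.2 equiv), EtOH/H2O, 35 °C
Reagents that add atoms: iodine, II; iodic acid, OI(=O)=O
Why: Electrophilic aromatic iodination with I2/HIO3 is directed by both hydroxyls to the carbon between them (ortho to the chelated hydroxyl), the known outcome for resacetophenone, and the only other free carbon is further deactivated by the neighbouring fluorine.

Step 3
Reactants: 3 1-(6-fluoro-2,4-dihydroxy-3-iodophenyl)ethan-1-one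
Product: 4 1-[6-fluoro-3-iodo-2,4-bis(methoxymethoxy)phenyl]ethan-1-one
Conditions: NaH (2.4 equiv), MOMCl (2.6 equiv), DMF, 0 °C to rt
Reagents that add atoms: chloromethyl methyl ether, COCCl
Why: Williamson-type O-alkylation of the two sodium phenoxides masks both phenols, including the chelated one, so that no phenoxide donates into the carbonyl during the later enolate and substitution steps.

Step 4
Reactants: 4 1-[6-fluoro-3-iodo-2,4-bis(methoxymethoxy)phenyl]ethan-1-one; 5 (S)-β-citronellene, (3S)-3,7-dimethylocta-1,6-diene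
Product: 6 1-[3-[(1E,3S)-3,7-dimethylocta-1,6-dien-1-yl]-6-fluoro-2,4-bis(methoxymethoxy)phenyl]ethan-1-one
Conditions: Pd(OAc)2 (10 mol %), Bu4NCl, NaHCO3, DMF, 70 °C
Reagents that add atoms: none
Why: Mizoroki–Heck reaction under ligand-free phase-transfer conditions, in which the aryl group adds to the terminal alkene carbon and syn β-hydride elimination toward the benzylic CH2 should give the conjugated (E)-styrene, while the trisubstituted alkene does not insert and the C3′ centre of 5 is carried over unchanged.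

Step 5
Reactants: 7 methyl 3,4-dihydroxybenzoate
Product: 8 methyl 3,4-bis(methoxymethoxy)benzoate
Conditions: NaH (2.2 equiv), MOMCl (2.4 equiv), DMF, 0 °C to rt
Reagents that add atoms: chloromethyl methyl ether, COCCl
Why: Williamson-type O-alkylation of the catechol dianion; the methyl ester is inert under these conditions.

Step 6
Reactants: 6 1-[3-[(1E,3S)-3,7-dimethylocta-1,6-dien-1-yl]-6-fluoro-2,4-bis(methoxymethoxy)phenyl]ethan-1-one; 8 methyl 3,4-bis(methoxymethoxy)benzoate
Product: 9 1-[3,4-bis(methoxymethoxy)phenyl]-3-[3-[(1E,3S)-3,7-dimethylocta-1,6-dien-1-yl]-6-fluoro-2,4-bis(methoxymethoxy)phenyl]propane-1,3-dione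
Conditions: LiN(SiMe3)2 (3 equiv), THF, −78 °C to rt; AcOH
Reagents that add atoms: none
Why: Crossed Claisen condensation, in which the lithium enolate of methyl ketone 6 attacks the non-enolisable ester 8 and a second equivalent of base removes the acidic proton of the 1,3-diketone, which drives the acylation to completion.

Step 7
Reactants: 9 1-[3,4-bis(methoxymethoxy)phenyl]-3-[3-[(1E,3S)-3,7-dimethylocta-1,6-dien-1-yl]-6-fluoro-2,4-bis(methoxymethoxy)phenyl]propane-1,3-dione
Product: 10 (3S)-3-[3,4-bis(methoxymethoxy)phenyl]-1-[3-[(1E,3S)-3,7-dimethylocta-1,6-dien-1-yl]-6-fluoro-2,4-bis(methoxymethoxy)phenyl]-3-hydroxypropan-1-one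
Conditions: RuCl(p-cymene)[(S,S)-TsDPEN] (3 mol %), HCO2H/Et3N (1:1), EtOAc, 30 °C
Reagents that add atoms: none
Why: Noyori–Ikariya asymmetric transfer hydrogenation, in which only the ring-B carbonyl should be reduced because the ring-A carbonyl carries two ortho substituents, and the (S,S)-ligand is expected to give the S carbinol in the same sense as acetophenone gives (S)-1-phenylethanol (aryl large, CH2 small); the antipodal ligand is at hand if the sense proves reversed.

Step 8
Reactants: 10 (3S)-3-[3,4-bis(methoxymethoxy)phenyl]-1-[3-[(1E,3S)-3,7-dimethylocta-1,6-dien-1-yl]-6-fluoro-2,4-bis(methoxymethoxy)phenyl]-3-hydroxypropan-1-one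
Product: 12 (2S)-2-[3,4-bis(methoxymethoxy)phenyl]-6-[(1E,3S)-3,7-dimethylocta-1,6-dien-1-yl]-5,7-bis(methoxymethoxy)-2,3-dihydro-4H-chromen-4-one, via lithium alkoxide 11 (not isolated)
Conditions: LiN(SiMe3)2 (0.98 equiv), THF/DMPU (4:1), −78 to 0 °C; AcOH
Reagents that add atoms: none
Why: The lithium alkoxide at C2 adds to C8a, the ring-A carbon ortho to the C4 carbonyl, to give a Meisenheimer adduct whose charge rests on the C4 enolate oxygen, and loss of fluoride as LiF restores ring A; this is an intramolecular SNAr (addition–elimination), the reaction type by which β-hydroxy or enolised 2-fluoroaryl ketones give chroman-4-ones and chromones. Ring C closes as a six-membered ring, 6-endo-trig with respect to the C4a=C8a bond of the aryl ketone (a vinylogous oxa-Michael addition followed by elimination). No stereocentre is formed, and C2 should keep the S configuration set in step 7 because the new bond is O–C(aryl) and no bond to C2 is made or broken. The step needs site selectivity (6- versus 8-substituted flavanone) and chemoselectivity over retro-aldol cleavage and E1cB dehydration. The site is fixed because fluorine sits on only one of the two carbons ortho to the acyl group and MOM ethers are not leaving groups. A lithium counter-ion, low temperature and slightly less than one equivalent of base are chosen to keep the alkoxide from fragmenting and to leave no base that could open the product by retro-oxa-Michael reaction.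

Step 9
Reactants: 12 (2S)-2-[3,4-bis(methoxymethoxy)phenyl]-6-[(1E,3S)-3,7-dimethylocta-1,6-dien-1-yl]-5,7-bis(methoxymethoxy)-2,3-dihydro-4H-chromen-4-one
Product: 14 (2S)-2-(3,4-dihydroxyphenyl)-6-[(1E,3S)-3,7-dimethylocta-1,6-dien-1-yl]-5,7-dihydroxy-2,3-dihydro-4H-chromen-4-one, via tetrakis(trimethylsilyl) ether 13 (not isolated)
Conditions: TMSOTf (8 equiv), 2,2′-bipyridyl (12 equiv), MeCN, 0 °C to rt; then H2O
Reagents that add atoms: none
Why: Silyl triflate/2,2′-bipyridyl cleavage of aryl MOM ethers converts each acetal without protic acid into an aryl trimethylsilyl ether and an N-(methoxymethyl)bipyridinium salt, and water then hydrolyses the silyl ethers, so that the electron-rich styrene and the trisubstituted alkene should not be cyclised and the C2 centre (no base present) should not be racemised.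

**Compound list**

1 | 5-fluororesorcinol (5-fluorobenzene-1,3-diol) | Oc1cc(O)cc(F)c1 | starting material
2 | 1-(2-fluoro-4,6-dihydroxyphenyl)ethan-1-one | CC(=O)c1c(O)cc(O)cc1F | intermediate
3 | 1-(6-fluoro-2,4-dihydroxy-3-iodophenyl)ethan-1-one | CC(=O)c1c(O)c(I)c(O)cc1F | intermediate
4 | 1-[6-fluoro-3-iodo-2,4-bis(methoxymethoxy)phenyl]ethan-1-one | CC(=O)c1c(OCOC)c(I)c(OCOC)cc1F | intermediate
5 | (S)-β-citronellene, (3S)-3,7-dimethylocta-1,6-diene | CC(C)=CCC[C@H](C)C=C | starting material
6 | 1-[3-[(1E,3S)-3,7-dimethylocta-1,6-dien-1-yl]-6-fluoro-2,4-bis(methoxymethoxy)phenyl]ethan-1-one | CC(C)=CCC[C@H](C)/C=C/c1c(OCOC)cc(F)c(C(C)=O)c1OCOC | intermediate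
7 | methyl 3,4-dihydroxybenzoate | COC(=O)c1ccc(O)c(O)c1 | starting material
8 | methyl 3,4-bis(methoxymethoxy)benzoate | COC(=O)c1ccc(OCOC)c(OCOC)c1 | intermediate
9 | 1-[3,4-bis(methoxymethoxy)phenyl]-3-[3-[(1E,3S)-3,7-dimethylocta-1,6-dien-1-yl]-6-fluoro-2,4-bis(methoxymethoxy)phenyl]propane-1,3-dione | CC(C)=CCC[C@H](C)/C=C/c1c(OCOC)cc(F)c(C(=O)CC(=O)c2ccc(OCOC)c(OCOC)c2)c1OCOC | intermediate
10 | (3S)-3-[3,4-bis(methoxymethoxy)phenyl]-1-[3-[(1E,3S)-3,7-dimethylocta-1,6-dien-1-yl]-6-fluoro-2,4-bis(methoxymethoxy)phenyl]-3-hydroxypropan-1-one | CC(C)=CCC[C@H](C)/C=C/c1c(OCOC)cc(F)c(C(=O)C[C@H](O)c2ccc(OCOC)c(OCOC)c2)c1OCOC | intermediate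
11 | lithium alkoxide of 10 | CC(C)=CCC[C@H](C)/C=C/c1c(OCOC)cc(F)c(C(=O)C[C@H]([O-])c2ccc(OCOC)c(OCOC)c2)c1OCOC.[Li+] | intermediate (not isolated)
12 | (2S)-2-[3,4-bis(methoxymethoxy)phenyl]-6-[(1E,3S)-3,7-dimethylocta-1,6-dien-1-yl]-5,7-bis(methoxymethoxy)-2,3-dihydro-4H-chromen-4-one | CC(C)=CCC[C@H](C)/C=C/c1c(OCOC)cc2c(c1OCOC)C(=O)C[C@@H](c1ccc(OCOC)c(OCOC)c1)O2 | intermediate
13 | (2S)-2-[3,4-bis(trimethylsilyloxy)phenyl]-6-[(1E,3S)-3,7-dimethylocta-1,6-dien-1-yl]-5,7-bis(trimethylsilyloxy)-2,3-dihydro-4H-chromen-4-one | CC(C)=CCC[C@H](C)/C=C/c1c(O[Si](C)(C)C)cc2c(c1O[Si](C)(C)C)C(=O)C[C@@H](c1ccc(O[Si](C)(C)C)c(O[Si](C)(C)C)c1)O2 | intermediate (not isolated)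
14 | (2S)-2-(3,4-dihydroxyphenyl)-6-[(1E,3S)-3,7-dimethylocta-1,6-dien-1-yl]-5,7-dihydroxy-2,3-dihydro-4H-chromen-4-one | CC(C)=CCC[C@H](C)/C=C/c1c(O)cc2c(c1O)C(=O)C[C@@H](c1ccc(O)c(O)c1)O2 | target

**Step count**

Total: 9 steps. Longest linear sequence: 8 steps (steps 1, 2, 3, 4, 6, 7, 8, 9); step 5 is the one-step side branch.

**Steps most likely to fail**

Step 8. Retro-aldol cleavage of the alkoxide, or its dehydration through the enolate (E1cB), may outrun attack on C8a, and residual base may open the product by retro-oxa-Michael reaction; each of these erodes or destroys the C2 centre. The fallback sets out from 10 and comes back at 12; it forms the same O–C8a bond while no enolisable ketone is present. Reduction of 10 with NaBH4 in MeOH at 0 °C would give the diol (1S,3RS)-1-[3,4-bis(methoxymethoxy)phenyl]-3-[3-[(1E,3S)-3,7-dimethylocta-1,6-dien-1-yl]-6-fluoro-2,4-bis(methoxymethoxy)phenyl]propane-1,3-diol F1. KN(SiMe3)2 with 18-crown-6 in THF at 60 °C would then close ring C by intramolecular SNAr of the C2 alkoxide on the fluoroarene (the benzylic alkoxide could only form a four-membered ring), giving the flavan-4-ol (2S,4RS)-2-[3,4-bis(methoxymethoxy)phenyl]-6-[(1E,3S)-3,7-dimethylocta-1,6-dien-1-yl]-5,7-bis(methoxymethoxy)-3,4-dihydro-2H-chromen-4-ol F2. Dess–Martin periodinane (NaHCO3, CH2Cl2) would reoxidise C4 and give 12.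

Step 4. Alkene insertion at the doubly ortho-substituted arylpalladium iodide may be slow, and re-addition of palladium hydride (chain walking) may move the double bond or scramble C3′. The fallback sets out from 4 and comes back at 6; it fixes the position of the double bond by an addition–elimination sequence instead of a Heck reaction. Nozaki–Hiyama–Kishi coupling of 4 with commercial (S)-citronellal (CC(C)=CCC[C@H](C)CC=O; CrCl2, catalytic NiCl2, DMF, rt), which leaves the methyl ketone alone, would give the carbinol 1-[6-fluoro-3-[(3S)-1-hydroxy-3,7-dimethyloct-6-en-1-yl]-2,4-bis(methoxymethoxy)phenyl]ethan-1-one F3 as a mixture of C1′ epimers. Syn elimination with Burgess reagent (toluene, 50 °C) can only go toward C2′ and should give the (E)-styrene 6.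

Step 9. Lewis-acid activation of the electron-rich styrene or of the trisubstituted alkene (cation–olefin cyclisation, addition) may compete while four acetals are being cleaved, or cleavage may stay incomplete. The fallback sets out from 4 and comes back at 14; the MOM ethers are removed before the acid-sensitive chain exists, and the chain is attached last under fluoride-labile protection.

- Claisen condensation of 4 with 8 (LiN(SiMe3)2, THF) would give the diketone 1-[3,4-bis(methoxymethoxy)phenyl]-3-[6-fluoro-3-iodo-2,4-bis(methoxymethoxy)phenyl]propane-1,3-dione F4.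
- Transfer hydrogenation as in step 7 would give the aldol (3S)-3-[3,4-bis(methoxymethoxy)phenyl]-1-[6-fluoro-3-iodo-2,4-bis(methoxymethoxy)phenyl]-3-hydroxypropan-1-one F5.
- Ring closure as in step 8 would give the iodoflavanone (2S)-2-[3,4-bis(methoxymethoxy)phenyl]-6-iodo-5,7-bis(methoxymethoxy)-2,3-dihydro-4H-chromen-4-one F6.
- HCl in MeOH at 50 °C would then give (2S)-2-(3,4-dihydroxyphenyl)-5,7-dihydroxy-6-iodo-2,3-dihydro-4H-chromen-4-one F7.
- TBSCl and imidazole in DMF would silylate all but the chelated 5-hydroxyl and give (2S)-2-[3,4-bis(tert-butyldimethylsilyloxy)phenyl]-7-(tert-butyldimethylsilyloxy)-5-hydroxy-6-iodo-2,3-dihydro-4H-chromen-4-one F8.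
- Heck coupling with 5 (Pd[P(t-Bu)3]2, Cy2NMe, dioxane, 60 °C) would give (2S)-2-[3,4-bis(tert-butyldimethylsilyloxy)phenyl]-7-(tert-butyldimethylsilyloxy)-6-[(1E,3S)-3,7-dimethylocta-1,6-dien-1-yl]-5-hydroxy-2,3-dihydro-4H-chromen-4-one F9.
- Bu4NF buffered with AcOH (THF, 0 °C) would give 14.

Further compounds

F1 | step 8 | (1S,3RS)-1-[3,4-bis(methoxymethoxy)phenyl]-3-[3-[(1E,3S)-3,7-dimethylocta-1,6-dien-1-yl]-6-fluoro-2,4-bis(methoxymethoxy)phenyl]propane-1,3-diol | CC(C)=CCC[C@H](C)/C=C/c1c(OCOC)cc(F)c(C(O)C[C@H](O)c2ccc(OCOC)c(OCOC)c2)c1OCOC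
F2 | step 8 | (2S,4RS)-2-[3,4-bis(methoxymethoxy)phenyl]-6-[(1E,3S)-3,7-dimethylocta-1,6-dien-1-yl]-5,7-bis(methoxymethoxy)-3,4-dihydro-2H-chromen-4-ol | CC(C)=CCC[C@H](C)/C=C/c1c(OCOC)cc2c(c1OCOC)C(O)C[C@@H](c1ccc(OCOC)c(OCOC)c1)O2
F3 | step 4 | 1-[6-fluoro-3-[(3S)-1-hydroxy-3,7-dimethyloct-6-en-1-yl]-2,4-bis(methoxymethoxy)phenyl]ethan-1-one | CC(C)=CCC[C@H](C)CC(O)c1c(OCOC)cc(F)c(C(C)=O)c1OCOC
F4 | step 9 | 1-[3,4-bis(methoxymethoxy)phenyl]-3-[6-fluoro-3-iodo-2,4-bis(methoxymethoxy)phenyl]propane-1,3-dione | O=C(CC(=O)c1ccc(OCOC)c(OCOC)c1)c1c(OCOC)c(I)c(OCOC)cc1F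
F5 | step 9 | (3S)-3-[3,4-bis(methoxymethoxy)phenyl]-1-[6-fluoro-3-iodo-2,4-bis(methoxymethoxy)phenyl]-3-hydroxypropan-1-one | O=C(C[C@H](O)c1ccc(OCOC)c(OCOC)c1)c1c(OCOC)c(I)c(OCOC)cc1F
F6 | step 9 | (2S)-2-[3,4-bis(methoxymethoxy)phenyl]-6-iodo-5,7-bis(methoxymethoxy)-2,3-dihydro-4H-chromen-4-one | Ic1c(OCOC)cc2c(c1OCOC)C(=O)C[C@@H](c1ccc(OCOC)c(OCOC)c1)O2
F7 | step 9 | (2S)-2-(3,4-dihydroxyphenyl)-5,7-dihydroxy-6-iodo-2,3-dihydro-4H-chromen-4-one | Ic1c(O)cc2c(c1O)C(=O)C[C@@H](c1ccc(O)c(O)c1)O2
F8 | step 9 | (2S)-2-[3,4-bis(tert-butyldimethylsilyloxy)phenyl]-7-(tert-butyldimethylsilyloxy)-5-hydroxy-6-iodo-2,3-dihydro-4H-chromen-4-one | Ic1c(O[Si](C)(C)C(C)(C)C)cc2c(c1O)C(=O)C[C@@H](c1ccc(O[Si](C)(C)C(C)(C)C)c(O[Si](C)(C)C(C)(C)C)c1)O2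
F9 | step 9 | (2S)-2-[3,4-bis(tert-butyldimethylsilyloxy)phenyl]-7-(tert-butyldimethylsilyloxy)-6-[(1E,3S)-3,7-dimethylocta-1,6-dien-1-yl]-5-hydroxy-2,3-dihydro-4H-chromen-4-one | CC(C)=CCC[C@H](C)/C=C/c1c(O[Si](C)(C)C(C)(C)C)cc2c(c1O)C(=O)C[C@@H](c1ccc(O[Si](C)(C)C(C)(C)C)c(O[Si](C)(C)C(C)(C)C)c1)O2
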